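The constants used here are those of an exercise; the result is computed.

A small charge of solid substrate goes into a stirred flask, and the dispute is whether it stays as a solid feeding a saturated solution or vanishes into a mixture of dissolved forms.

solid substrate 0.40 M; time 2.0 h

    starting material ⇌ isomer of the product A (K1 = 2.4, k1 = 0.0097 s⁻¹)
    starting material ⇌ dormant form (K2 = 0.36, k2 = 0.0053 s⁻¹)
    starting material ⇌ target (K3 = 2.1, k3 = 0.014 s⁻¹)
    target ⇌ isomer of the product B (K4 = 2.3, k4 = 0.034 s⁻¹)
    solid substrate ⇌ starting material, rate k5*(cs5 - [starting material]) while solid is left; crystals form when [starting material] > cs5 (cs5 = 0.17 M, k5 = 0.41 s⁻¹)

- solid, in amounts per volume of the solution: solid substrate
- at the start none of the solid substrate is in solution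
- what has only dissolved of solid substrate counts as not reacted
- the reaction counts as stopped when no species that holds the solid substrate changes by six tenths of a point or more over the second half of the time
- run time (flask): 2.0 h

- the state of affairs at 2.0 h: stopped, and by what, or still going (for what has run out or reacted, a solid counts together with what of it has only dissolved) (all of the solid substrate has reacted / it is still moving / forward and back rates have come level)
- how much target there is at 2.0 h, in percent of the solid substrate charged
- how much isomer of the product B there is at 2.0 h, in percent of the solid substrate charged

Two chemists disagree. The first says the solid rules: while it lies there, c(starting material) stands at the solubility 0.17 M, so level step rates put c(target) at 0.357 M, which is 89.2% of the charge. The second says the charge rules: it dissolves completely and is shared out by the equilibrium constants, which is thermodynamic control.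

My own reckoning tests the first view. With the steps level, each unit of starting material stands beside 2.4 of isomer of the product A, 0.36 of dormant form, 2.1 of target and 4.83 of isomer of the product B, so the dissolved forms add up to 10.7 units. Multiplied by the solubility, this gives 1.82 M, the capacity of the solution: the total charge that the dissolved forms hold at equilibrium when starting material stands at its solubility. The charge of 0.40 M is less than this capacity, so the solution cannot stay saturated at equilibrium, and the second view wins in my reckoning. Isomer of the product B at solubility level, 0.821 M, is by itself more than the charge.

The time looks long enough too. The return from isomer of the product A, by its backward rate alone, has a half-life of 2.86 min, much shorter than the run of 2.0 h. I therefore expect level rates, with target at 19.6% and isomer of the product B at 45.2%.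

The forecast, on the second chemist's side, gave forward and back rates have come level, with 19.6% target and 45.2% isomer of the product B: “the run ends at equilibrium rather than by complete consumption”.

The simulation gives forward and back rates have come level, with 19.6% target and 45.2% isomer of the product B.

In this flask the half-life of target by the forward rate alone of its turning into isomer of the product B is 0.34 min at 2.00 h, shorter than the 2.0 h of the run, and the backward turnover of that step comes to 99.0% of the forward one. This flask's charge is 22.0% of the capacity 1.82 M, and the neighbour flask with 0.10 M, further below it, reads 19.6% target. The first chemist's region lies above the capacity: the target answer has moved by 5 points at 2.44 M of solid substrate, where target at solubility level makes 14.6% of the charge.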